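The pitfall in the midnight and dawn runs is to call the target flat and average each column, which blurs any small fall when the top of the curve is what is asked.

| setting | midnight | dawn | flask |
|---|---|---|---|
| starting material | 1 mM | 1 mM | 1.0 mM |
| partner | 0.55 equiv | 0.83 equiv | 1.10 equiv |
| second substrate | 1 equiv | 1 equiv | 1.00 equiv |
| third substrate | 1 equiv (fed, over 1.5 min) | 1 equiv (fed, over 1.5 min) | 1.00 equiv (fed, over 1.5 min) |
| remark | run made earlier | run made earlier |  |
| time |  |  | 50 min |

| midnight: time / min | midnight: target / % | dawn: time / min | dawn: target / % |
|---|---|---|---|
| 0.500 | 13.1 | 0.500 | 19.6 |
| 1.33 | 12.8 | 1.33 | 20.0 |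
| 3.00 | 12.9 | 3.00 | 19.3 |
| 8.00 | 11.8 | 8.00 | 18.6 |
| 20.0 | 12.2 | 20.0 | 19.2 |
| 50.0 | 12.0 | 50.0 | 19.2 |

(scatter of a reading: 0.5 percentage points)

- the numbers in the tables scatter by 0.5 percentage points (one standard deviation)
- reactions considered so far: starting material + partner -> target; second substrate + partner -> second product; third substrate + partner -> third product; partner -> decomposed reagent; target <-> isomer of the product

1. the moment within 50 min at which there is most target
2. the amount of target, in percent of the starting material charged, at that time

I take the readings up to 3.00 min as the early level, 12.9% at midnight and 19.6% at dawn. Per equivalent of partner these give 23.5% and 23.7%, a gap smaller than the scatter of one reading. So I pool them into one carried number, the early yield per equivalent of partner, 23.6%, and for the flask with 1.10 equiv I reckon a top of 26.0%.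

The late level, from 8.00 min on, is 12.0% and 19.0%. The weak link is this fall: the drops read 0.90 percentage points and 0.60 points, beside a scatter of 0.5 points on one reading. I reforge it as one pooled fraction, 4.81% of the early level, and from that I estimate 24.7% for the flask by 50 min. The early level already stands at the first sample, so I place the top between 0.500 min and 1.33 min.

The forecast says 28% at 1.5 min, on the ground that “The yield is set by competition for the partner”. That is higher than my 26.0% and later than my window.

The flask gives 26.6% at 0.865 min, earlier than the forecast's time.

    starting material + partner → target (k = 21.0 L mol⁻¹ s⁻¹)
    second substrate + partner → second product (k = 19.0 L mol⁻¹ s⁻¹)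
    third substrate + partner → third product (k = 100 L mol⁻¹ s⁻¹)
    partner → decomposed reagent (k = 0.0240 s⁻¹)
    target ⇌ isomer of the product (K = 0.170, k = 0.00200 s⁻¹)

That top is 24.2% per equivalent, beside my 23.6%, and by 50.0 min the flask holds 24.4% target and 4.16% isomer of the product, with 0% of the partner, the limiting reagent, left. In the neighbour flask with 4.40 equiv of partner, the other charges as in the recipe, the same reckoning gives 104%, more than the starting material charged. That neighbour flask gives 77.3%, or 17.6% per equivalent, with 15.4% of its starting material left at 50.0 min.

(The earlier runs and the new flask were generated by integration with constants of no real substance, and the scatter is random.)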